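A direct plan would make flavone unit 1 first from an acetylated 2,6-dimethoxyhydroquinone (chalcone, oxidative cyclisation), free its 6-hydroxyl to give A1, arylate A1 with 4-fluorobenzaldehyde A2 by SNAr to aldehyde A3, build unit 2 on A3 by a second chalcone/cyclisation sequence to the protected biflavone A4, and finish with a Lewis acid. Its weakest steps would be:
- the SNAr O-arylation, because the 6-phenoxide lies between two methoxy groups and would need hot carbonate on a base-sensitive pyranone;
- the final ether cleavage, because one reagent would have to remove two benzyl ethers and exactly one of four methyl ethers;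
- the benzylation/hydrogenolysis pair at O6, which would add two steps but no skeletal complexity.

The route would disconnect ring A of flavone unit 1 (C4a, C5, C6, C7, C8, C8a) at C8–C8a and C4a–C5, so that the hindered C6–O–C4''' ether is never made on an arene: the oxygen is attached by SN2 to the sp3 carbon of an acetoacetate that later becomes C6. In the key step a γ-lithiated 2-aryloxy-3-methoxycrotonate, carrying the finished unit 2, displaces the methylthio group of a 2-(methylthio)-6-aryl-4-pyranone and closes by Claisen acylation of the pyranone C3. One operation would thus join the halves, build ring A and place 5-OH, 6-OAr and 7-OMe unambiguously, which removes the O-arylation, the selective demethylation and the 6-O protection.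

Key step: step 6

Assumption: 1, 5 and 7 are taken as purchased; 9 is carried on as its mixture of double-bond isomers, since both should give the same dienolate; the target has no stereocentre.

**Step 1**
Reactants: 1 4,4-bis(methylthio)but-3-en-2-one; 2 4-methoxybenzoyl chloride
Product: 3 1-(4-methoxyphenyl)-5,5-bis(methylthio)pent-4-ene-1,3-dione
Conditions: LiN(SiMe3)2 (2.1 equiv), THF, −78 °C; 2 (1.0 equiv), −78 to 0 °C; AcOH quench
Reagents that add atoms: none
Why: In this crossed Claisen-type C-acylation the kinetic lithium enolate of the methyl ketone attacks the non-enolisable acid chloride, and the second equivalent of base turns the 1,3-diketone into its enolate at once, which should suppress O-acylation and double acylation while the ketene dithioacetal stays untouched.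

**Step 2**
Reactants: 3 1-(4-methoxyphenyl)-5,5-bis(methylthio)pent-4-ene-1,3-dione
Product: 4 6-(4-methoxyphenyl)-2-(methylthio)-4H-pyran-4-one
Conditions: p-TsOH·H2O (10 mol%), toluene, 80 °C, N2 sweep (bleach trap)
Reagents that add atoms: none
Why: Acid-catalysed intramolecular addition–elimination (6-endo oxa-Michael closure of the enol oxygen of the aroyl ketone on the ketene dithioacetal carbon, then loss of MeSH), the reaction type that gives 2-(methylthio)chromones from ketene dithioacetals of 2'-hydroxyacetophenones, should close ring C of unit 1 as the only possible six-membered ring.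

**Step 3**
Reactants: 5 apigenin
Product: 6 7-(benzyloxy)-5-hydroxy-2-(4-hydroxyphenyl)-4H-chromen-4-one
Conditions: BnBr (1.0 equiv), K2CO3 (1.05 equiv), DMF, rt
Reagents that add atoms: benzyl bromide, BrCc1ccccc1
Why: In this Williamson etherification under limiting base the 7-OH (para to the C4 carbonyl) is the most acidic phenol, the 4'-OH is less acidic and the chelated 5-OH is inert, so mono-benzylation should fall mainly on O7.

**Step 4**
Reactants: 6 7-(benzyloxy)-5-hydroxy-2-(4-hydroxyphenyl)-4H-chromen-4-one; 7 racemic methyl 2-chloro-3-oxobutanoate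
Product: 8 racemic methyl 2-{4-[7-(benzyloxy)-5-hydroxy-4-oxo-4H-chromen-2-yl]phenoxy}-3-oxobutanoate
Conditions: 7 (1.3 equiv), K2CO3 (2 equiv), KI (10 mol%), acetone, 55 °C
Reagents that add atoms: none
Why: Williamson-type SN2 displacement of the activated secondary chloride by the 4'-phenoxide, the standard route to 2-aryloxyacetoacetates, forms the future C6–O bond on an sp3 carbon where ortho substituents play no part; the hydrogen-bonded 5-OH should not alkylate, and the new stereocentre is racemic and disappears in step 5.

**Step 5**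
Reactants: 8 racemic methyl 2-{4-[7-(benzyloxy)-5-hydroxy-4-oxo-4H-chromen-2-yl]phenoxy}-3-oxobutanoate
Product: 9 methyl 2-{4-[7-(benzyloxy)-5-hydroxy-4-oxo-4H-chromen-2-yl]phenoxy}-3-methoxybut-2-enoate (E/Z mixture)
Conditions: HC(OMe)3 (10 equiv), p-TsOH·H2O (5 mol%), ClCH2CH2Cl, 60 °C; Et3N quench
Reagents that add atoms: trimethyl orthoformate, COC(OC)OC
Why: Acid-catalysed enol ether formation (ketalisation by the orthoformate, then loss of MeOH into conjugation with the ester), the usual preparation of 3-methoxycrotonates from acetoacetates, should methylate only the ketone oxygen because phenols, the benzyl ether and the chromone are inert to orthoformate and acid.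

**Step 6**
Reactants: 9 methyl 2-{4-[7-(benzyloxy)-5-hydroxy-4-oxo-4H-chromen-2-yl]phenoxy}-3-methoxybut-2-enoate; 4 6-(4-methoxyphenyl)-2-(methylthio)-4H-pyran-4-one
Product: 11 7''-O-benzylcryptomerin B (6-{4-[7-(benzyloxy)-5-hydroxy-4-oxo-4H-chromen-2-yl]phenoxy}-5-hydroxy-7-methoxy-2-(4-methoxyphenyl)-4H-chromen-4-one), via pyranonyl crotonate 10 (not isolated)
Conditions: 9, LiN(SiMe3)2 (2.2 equiv), THF/DMPU, −78 °C; LiN(iPr)2 (1.1 equiv), −78 °C; 4 (1.0 equiv), −78 °C to rt; AcOH quench
Reagents that add atoms: none
Why: Proposed new method: after lithiation of the 5-OH, γ-deprotonation of 9 by LiN(iPr)2 should give the extended ester dienolate, whose terminal carbon adds to C2 of pyranone 4, the only ring position where conjugate addition becomes irreversible through loss of methanethiolate, to give 10 (addition–elimination at a vinylogous thioester). The spare amide base then removes the doubly activated C8–H of 10, and the pyranone enolate carbon (C3 of the pyranone, the future C4a) acylates the ester carbonyl in a 6-exo-trig Claisen (Dieckmann-type) closure; loss of methoxide and tautomerisation of the cyclohexadienone give aromatic ring A as its chelated lithium 5-phenoxide, the thermodynamic sink. The closest known reaction type is the Staunton–Weinreb annulation, in which a lithiated ortho-toluate adds to a 4-methoxypyran-2-one and closes by Dieckmann condensation with loss of methanol, together with the anionic annulations of γ-lithiated 3-methoxycrotonates. Regiochemistry is fixed by the precursor, since the ester carbon becomes C5 (OH), the aryloxy carbon C6, the enol ether carbon C7 (OMe) and the former methyl C8, so no C8-linked isomer can arise, and no stereocentre is formed. The step needs γ- and not α-attack of the dienolate, which the fully substituted α-carbon secures, and it needs the Claisen closure to win over aldol attack on the pyranone carbonyl, which is reversible and cannot aromatise; the double-bond geometry of 9 should equilibrate in the dienolates of 9 and 10, and the lithium 5-phenoxide keeps the chromone of unit 2 electron-rich and unreactive.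

**Step 7**
Reactants: 11 7''-O-benzylcryptomerin B
Product: 12 Cryptomerin B (6-[4-(5,7-dihydroxy-4-oxo-4H-chromen-2-yl)phenoxy]-5-hydroxy-7-methoxy-2-(4-methoxyphenyl)-4H-chromen-4-one)
Conditions: H2 (1 atm), Pd/C (10% Pd), THF/MeOH, rt; 11 freed of sulfur residues beforehand
Reagents that add atoms: none
Why: Catalytic hydrogenolysis should cleave the single benzyl aryl ether, while the two methyl ethers, the diaryl ether and the pyranone C2=C3 bonds are not expected to react at 1 atm and room temperature.

**Compound list**
1 | 4,4-bis(methylthio)but-3-en-2-one | CC(=O)C=C(SC)SC | starting material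
2 | 4-methoxybenzoyl chloride | COc1ccc(cc1)C(Cl)=O | starting material
3 | 1-(4-methoxyphenyl)-5,5-bis(methylthio)pent-4-ene-1,3-dione | COc1ccc(cc1)C(=O)CC(=O)C=C(SC)SC | intermediate
4 | 6-(4-methoxyphenyl)-2-(methylthio)-4H-pyran-4-one | COc1ccc(cc1)-c1cc(=O)cc(SC)o1 | intermediate
5 | apigenin, 5,7-dihydroxy-2-(4-hydroxyphenyl)-4H-chromen-4-one | O=c1cc(-c2ccc(O)cc2)oc2cc(O)cc(O)c12 | starting material
6 | 7-(benzyloxy)-5-hydroxy-2-(4-hydroxyphenyl)-4H-chromen-4-one | O=c1cc(-c2ccc(O)cc2)oc2cc(OCc3ccccc3)cc(O)c12 | intermediate
7 | racemic methyl 2-chloro-3-oxobutanoate | COC(=O)C(Cl)C(C)=O | starting material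
8 | racemic methyl 2-{4-[7-(benzyloxy)-5-hydroxy-4-oxo-4H-chromen-2-yl]phenoxy}-3-oxobutanoate | COC(=O)C(Oc1ccc(cc1)-c1cc(=O)c2c(O)cc(OCc3ccccc3)cc2o1)C(C)=O | intermediate
9 | methyl 2-{4-[7-(benzyloxy)-5-hydroxy-4-oxo-4H-chromen-2-yl]phenoxy}-3-methoxybut-2-enoate, mixture of E and Z isomers | COC(=O)C(Oc1ccc(cc1)-c1cc(=O)c2c(O)cc(OCc3ccccc3)cc2o1)=C(C)OC | intermediate
10 | methyl 2-{4-[7-(benzyloxy)-5-hydroxy-4-oxo-4H-chromen-2-yl]phenoxy}-3-methoxy-4-[6-(4-methoxyphenyl)-4-oxo-4H-pyran-2-yl]but-2-enoate, formed in the flask, double-bond geometry not fixed | COC(=O)C(Oc1ccc(cc1)-c1cc(=O)c2c(O)cc(OCc3ccccc3)cc2o1)=C(OC)Cc1cc(=O)cc(o1)-c1ccc(OC)cc1 | intermediate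
11 | 7''-O-benzylcryptomerin B, 6-{4-[7-(benzyloxy)-5-hydroxy-4-oxo-4H-chromen-2-yl]phenoxy}-5-hydroxy-7-methoxy-2-(4-methoxyphenyl)-4H-chromen-4-one | COc1ccc(-c2cc(=O)c3c(O)c(Oc4ccc(-c5cc(=O)c6c(O)cc(OCc7ccccc7)cc6o5)cc4)c(OC)cc3o2)cc1 | intermediate
12 | Cryptomerin B, 6-[4-(5,7-dihydroxy-4-oxo-4H-chromen-2-yl)phenoxy]-5-hydroxy-7-methoxy-2-(4-methoxyphenyl)-4H-chromen-4-one | COc1ccc(-c2cc(=O)c3c(O)c(Oc4ccc(-c5cc(=O)c6c(O)cc(O)cc6o5)cc4)c(OC)cc3o2)cc1 | target

Total step count: 7. Longest linear sequence: 5 steps (steps 3 to 7, from apigenin); the pyranone branch (steps 1 and 2) joins at step 6.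

**Steps most likely to fail**

Step 6 (proposed new method). The dienolate may add to the aryl-bearing C6 or to the carbonyl of the pyranone and open the ring, the sequence may stall at the substitution product without Claisen closure, or excess amide base may lithiate C3 of flavone unit 2. The fallback uses known chemistry and sets out from 5 and 6. Apigenin 5 would be methylated at O7 and O4' (Me2SO4, K2CO3, acetone; the chelated 5-OH is spared) to 5-hydroxy-7-methoxy-2-(4-methoxyphenyl)-4H-chromen-4-one F1. Iodination of F1 ortho to the free 5-OH (benzyltrimethylammonium dichloroiodate, CaCO3, CH2Cl2/MeOH, rt) would give 5-hydroxy-6-iodo-7-methoxy-2-(4-methoxyphenyl)-4H-chromen-4-one F2. A copper-catalysed Ullmann diaryl ether coupling of F2 with the 4'-OH of 6 (CuI, N,N-dimethylglycine, Cs2CO3, dioxane, 100 °C) would come back to the route at 11. This forms the hindered C6–O bond directly and would be expected to need forcing conditions.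

Step 4. The chloro keto ester may be consumed as its own enolate or lose its acetyl group by retro-Claisen cleavage before the weakly nucleophilic 4'-phenoxide is alkylated. The fallback sets out from 6 and replaces the SN2 reaction by a carbene O–H insertion: methyl 2-diazo-3-oxobutanoate F3 with Rh2(OAc)4 (1 mol%) in ClCH2CH2Cl at 80 °C should insert into the 4'-OH of 6 under neutral conditions and come back to the route at 8.

Step 3. Poor site selectivity between O7 and O4' may give mixtures with the 4'-benzyl and 7,4'-dibenzyl ethers. The fallback sets out from commercial racemic naringenin F4 and moves the benzylation to a flavanone, where the 4'-OH is an ordinary, non-conjugated phenol. F4 would be benzylated at O7 (BnBr, K2CO3, acetone, rt) to racemic 7-O-benzylnaringenin F5. Dehydrogenation of F5 with catalytic I2 in DMSO at 120 °C would remove the stereocentre and come back to the route at 6.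

**Further compounds**
F1 | step 6 | 5-hydroxy-7-methoxy-2-(4-methoxyphenyl)-4H-chromen-4-one | COc1ccc(cc1)-c1cc(=O)c2c(O)cc(OC)cc2o1
F2 | step 6 | 5-hydroxy-6-iodo-7-methoxy-2-(4-methoxyphenyl)-4H-chromen-4-one | COc1ccc(cc1)-c1cc(=O)c2c(O)c(I)c(OC)cc2o1
F3 | step 4 | methyl 2-diazo-3-oxobutanoate | COC(=O)C(=[N+]=[N-])C(C)=O
F4 | step 3 | racemic naringenin, 5,7-dihydroxy-2-(4-hydroxyphenyl)chroman-4-one | O=C1CC(c2ccc(O)cc2)Oc2cc(O)cc(O)c12
F5 | step 3 | racemic 7-(benzyloxy)-5-hydroxy-2-(4-hydroxyphenyl)chroman-4-one | O=C1CC(c2ccc(O)cc2)Oc2cc(OCc3ccccc3)cc(O)c12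
A1 | direct plan | 6-hydroxy-5,7-dimethoxy-2-(4-methoxyphenyl)-4H-chromen-4-one | COc1ccc(-c2cc(=O)c3c(OC)c(O)c(OC)cc3o2)cc1
A2 | direct plan | 4-fluorobenzaldehyde | O=Cc1ccc(F)cc1
A3 | direct plan | 4-{[5,7-dimethoxy-2-(4-methoxyphenyl)-4-oxo-4H-chromen-6-yl]oxy}benzaldehyde | COc1ccc(-c2cc(=O)c3c(OC)c(Oc4ccc(C=O)cc4)c(OC)cc3o2)cc1
A4 | direct plan | 6-{4-[5,7-bis(benzyloxy)-4-oxo-4H-chromen-2-yl]phenoxy}-5,7-dimethoxy-2-(4-methoxyphenyl)-4H-chromen-4-one | COc1ccc(-c2cc(=O)c3c(OC)c(Oc4ccc(-c5cc(=O)c6c(OCc7ccccc7)cc(OCc7ccccc7)cc6o5)cc4)c(OC)cc3o2)cc1
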